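**Plan**

- Cuts: the depsidone ester C(=O)–O bond and the diaryl ether O–C(ring A) bond (ring A comes from a 2-fluorobenzoate); the lactol ring, back to an ortho-formyl diethylbenzamide; the acetoxymethyl group, back to a dimethylaminomethyl group; and on ring B the aryl–C(=O) and aryl–CHO bonds.
- Enabling feature: ring B is a hexasubstituted benzene with oxygens at 1, 2 and 4, and each of its three carbon substituents is ortho to one of them. The two lactol-ring carbons are adjacent, the carbonyl carbon ortho to the phenol oxygen and the lactol carbon ortho to the diaryl-ether oxygen. A carbamate on the phenol oxygen can therefore hand over its carbonyl to the first site and then, as an amide, direct metalation to the second.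
- Forward: 3,4-dimethoxyphenol is carbamoylated and aminomethylated between its oxygens, and the double lithiation fills ring B. The catechol oxygens are kept as two methyl ethers, not as a dioxole, so that the new formyl group lets BCl3 free only the oxygen beside it. Ring A is joined there as the aryl ether, the seven-membered lactone is closed at step 11, the amine is exchanged for acetate, and the five-membered lactol ring is closed last at step 13.
- Stereochemistry: the lactol carbon is the only stereocentre. It forms as a racemate and epimerizes through the ring-opened formyl acid, so the (S)-enantiomer is taken at the very end by chiral chromatography with recycling of the (R)-form and is held by crystallization.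

Key step: step 3

Remark (assumption): the lactol carbon is taken to hold its configuration in the crystal and in cold, slightly acidic aprotic solution, but not in warm protic or basic media; all earlier intermediates are carried without regard to this centre.

**Route**

Step 1
Reactants: 1 3,4-dimethoxyphenol; 2 N,N-diethylcarbamoyl chloride
Product: 3 3,4-dimethoxyphenyl N,N-diethylcarbamate
Conditions: K2CO3, MeCN, 80 °C
Reagents that add atoms: N,N-diethylcarbamoyl chloride 2, CCN(CC)C(Cl)=O
Why: Acyl substitution of the phenoxide on the carbamoyl chloride (O-carbamoylation) should give the aryl O-carbamate, the strongest oxygen-based director for the lithiations that follow.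

Step 2
Reactants: 3 3,4-dimethoxyphenyl N,N-diethylcarbamate; 4 N,N-dimethylmethylideneammonium iodide
Product: 7 2-[(dimethylamino)methyl]-3,4-dimethoxyphenyl N,N-diethylcarbamate, via aryllithium 5 (not isolated), via arylmagnesium bromide 6 (not isolated)
Conditions: s-BuLi, TMEDA, THF, −78 °C; MgBr2·OEt2, −78 °C; then 4, −78 °C to rt
Reagents that add atoms: N,N-dimethylmethylideneammonium iodide 4, C=[N+](C)C.[I-]
Why: Directed ortho-metalation should occur at the hydrogen between the carbamate and the 3-methoxyl, which both acidify and coordinate it; the aryllithium does not rearrange at −78 °C and is moved to magnesium so that it cannot do so on warming, and the aryl Grignard then adds to the iminium salt (Mannich-type aminomethylation).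

Step 3
Reactants: 7 2-[(dimethylamino)methyl]-3,4-dimethoxyphenyl N,N-diethylcarbamate; 8 N,N-dimethylformamide
Product: 12 N,N-diethyl 3-[(dimethylamino)methyl]-6-formyl-2-hydroxy-4,5-dimethoxybenzamide, via ortho-lithiated carbamate 9 (not isolated), via lithium salicylamide phenolate 10 (not isolated), via ring-lithiated phenolate 11 (not isolated)
Conditions: s-BuLi (1.2 equiv), TMEDA, THF, −78 °C to rt; then s-BuLi (2.2 equiv), TMEDA, −78 to −40 °C; DMF, −78 °C to rt; aq. NH4Cl
Reagents that add atoms: N,N-dimethylformamide 8, CN(C)C=O
Why: s-BuLi/TMEDA removes the only hydrogen ortho to the carbamate to give aryllithium 9, and on warming this carbanion attacks the carbamoyl carbon through a four-centre transition state, the 1,3 oxygen-to-carbon shift (anionic ortho-Fries rearrangement) forming the aryl–C(=O)N bond and lithium phenolate 10. A second charge of s-BuLi/TMEDA then removes the last ring hydrogen, which lies between the new tertiary amide and a methoxyl, and DMF traps the resulting 11 to give the aryl–CHO bond after collapse of the hemiaminal on work-up (amide-directed ortho-lithiation and formylation). Both halves are standard directed-metalation chemistry of aryl O-carbamates and benzamides, normally run as separate steps with the phenol capped; here they are telescoped with the phenol carried as its lithium salt, which costs one extra equivalent of base. No ring closes and no stereocentre is formed. The step needs site selectivity only, and the substrate secures it: the carbamate has a single free ortho position, the benzylic CH2 next to nitrogen is too weakly acidic for lateral metalation under these kinetic conditions, after the shift only one ring hydrogen is left, and the doubly flanked diethylamide resists addition of s-BuLi at −78 °C.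

Step 4
Reactants: 12 N,N-diethyl 3-[(dimethylamino)methyl]-6-formyl-2-hydroxy-4,5-dimethoxybenzamide
Product: 13 N,N-diethyl 3-[(dimethylamino)methyl]-6-formyl-2,5-dihydroxy-4-methoxybenzamide
Conditions: BCl3 (3.5 equiv), CH2Cl2, −78 to 0 °C; aq. NaHCO3
Reagents that add atoms: none
Why: BCl3 should bind between the formyl oxygen and the neighbouring methoxy oxygen, and chloride then removes only that methyl group (chelation-controlled O-demethylation ortho to a carbonyl), leaving the other methoxyl, which has no carbonyl neighbour, and the hindered amide untouched.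

Step 5
Reactants: 14 3-fluoro-5-methylphenol
Product: 15 1-fluoro-3-methoxy-5-methylbenzene
Conditions: MeI, K2CO3, acetone, 56 °C
Reagents that add atoms: iodomethane, CI
Why: Williamson ether synthesis on the phenoxide; the methyl ether serves as lithiation director and protects the ring A phenol until step 10.

Step 6
Reactants: 15 1-fluoro-3-methoxy-5-methylbenzene; 8 N,N-dimethylformamide
Product: 17 2-fluoro-6-methoxy-4-methylbenzaldehyde, via aryllithium 16 (not isolated)
Conditions: n-BuLi, THF, −78 °C; DMF; aq. NH4Cl
Reagents that add atoms: N,N-dimethylformamide 8, CN(C)C=O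
Why: Directed ortho-metalation: fluorine and methoxyl jointly acidify the hydrogen between them, and the aryllithium is formylated by DMF, while −78 °C avoids loss of LiF to an aryne.

Step 7
Reactants: 17 2-fluoro-6-methoxy-4-methylbenzaldehyde
Product: 18 3-bromo-2-fluoro-6-methoxy-4-methylbenzaldehyde
Conditions: NBS, DMF, rt, dark
Reagents that add atoms: N-bromosuccinimide, O=C1CCC(=O)N1Br
Why: Electrophilic aromatic bromination should go para to the methoxyl and ortho to fluorine, meta to the formyl group, the other open position being squeezed between methoxyl and methyl.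

Step 8
Reactants: 18 3-bromo-2-fluoro-6-methoxy-4-methylbenzaldehyde
Product: 21 tert-butyl 2-fluoro-3-formyl-4-methoxy-6-methylbenzoate, via lithium alpha-amino alkoxide 19 (not isolated), via lithiated alkoxide 20 (not isolated)
Conditions: LiN(Me)CH2CH2NMe2 (from the diamine and n-BuLi), THF, −78 °C; n-BuLi, −78 °C; Boc2O, −78 to −20 °C; aq. NH4Cl
Reagents that add atoms: di-tert-butyl dicarbonate, CC(C)(C)OC(=O)OC(=O)OC(C)(C)C
Why: The lithium amide adds to the aldehyde and masks it as an alpha-amino alkoxide (Comins in situ protection), bromine–lithium exchange then gives the aryllithium, which Boc2O acylates to the tert-butyl ester, and aqueous work-up returns the aldehyde; at −78 °C the ortho-fluoro aryllithium should not lose LiF.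

Step 9
Reactants: 13 N,N-diethyl 3-[(dimethylamino)methyl]-6-formyl-2,5-dihydroxy-4-methoxybenzamide; 21 tert-butyl 2-fluoro-3-formyl-4-methoxy-6-methylbenzoate
Product: 22 tert-butyl 2-{3-(diethylcarbamoyl)-5-[(dimethylamino)methyl]-2-formyl-4-hydroxy-6-methoxyphenoxy}-3-formyl-4-methoxy-6-methylbenzoate
Conditions: Cs2CO3 (1.2 equiv), degassed DMSO, argon, 70 °C
Reagents that add atoms: none
Why: Nucleophilic aromatic substitution by addition–elimination: the fluoride of 21 is activated by the ortho formyl and ortho ester groups, and of the two phenols of 13 the one beside the formyl group is the more acidic and the less crowded, the other lying between the amide and the aminomethyl group; oxygen is excluded because 13 is a hydroquinone.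

Step 10
Reactants: 22 the diaryl ether of step 9
Product: 23 2-{3-(diethylcarbamoyl)-5-[(dimethylamino)methyl]-2-formyl-4,6-dihydroxyphenoxy}-3-formyl-4-hydroxy-6-methylbenzoic acid
Conditions: BBr3 (8 equiv), CH2Cl2, −78 °C to rt; H2O
Reagents that add atoms: none
Why: Lewis-acid ether cleavage with BBr3 should remove both aryl methyl ethers and the tert-butyl ester in one operation, whereas the diaryl ether, the aldehydes and the tertiary amide are inert to it.

Step 11
Reactants: 23 the seco acid of step 10
Product: 24 N,N-diethyl 9-[(dimethylamino)methyl]-4,6-diformyl-3,8-dihydroxy-1-methyl-11-oxo-11H-dibenzo[b,e][1,4]dioxepine-7-carboxamide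
Conditions: (CF3CO)2O, CF3CO2H, CH2Cl2 (high dilution), 0 °C to rt; then MeOH, aq. NaHCO3, 0 °C
Reagents that add atoms: none
Why: Trifluoroacetic anhydride activates the hindered benzoic acid (acylium-type activation), and the ring B phenol next to the ether oxygen captures it to close the seven-membered lactone (depsidone lactonization); dilution favours the ring over oligomers, and the cold bicarbonate wash cleaves adventitious aryl trifluoroacetates.

Step 12
Reactants: 24 the depsidone amine of step 11
Product: 26 [7-(diethylcarbamoyl)-4,6-diformyl-3,8-dihydroxy-1-methyl-11-oxo-11H-dibenzo[b,e][1,4]dioxepin-9-yl]methyl acetate, via benzylic trimethylammonium iodide 25 (not isolated)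
Conditions: MeI, acetone, rt, dark; evaporate; NaOAc, AcOH, 80 °C
Reagents that add atoms: sodium acetate, CC(=O)[O-].[Na+]
Why: Menshutkin quaternization makes trimethylamine a leaving group, and the ortho-hydroxybenzyl ammonium salt then exchanges it for acetate by elimination–addition through the ortho-quinone methide, the usual path from phenolic Mannich bases to acetoxymethyl phenols; no free carboxylic acid is present at this stage to compete for MeI.

Step 13
Reactants: 26 the acetate of step 12
Product: 27 rac-galbinic acid
Conditions: TsOH·H2O (1.5 equiv), AcOH, 70 °C; then H2O, rt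
Reagents that add atoms: water, O
Why: Anchimerically assisted amide hydrolysis: the amide oxygen adds to the protonated ortho aldehyde to give a cyclic iminium ether, water adds and diethylamine leaves to form the 3-hydroxyphthalide ring, while the acetic acid solvent holds the benzylic acetate by mass action; the new lactol stereocentre forms without control, as the racemate.

Step 14
Reactants: 27 rac-galbinic acid
Product: 28 (S)-galbinic acid
Conditions: preparative SFC on immobilized amylose tris(3,5-dimethylphenylcarbamate), CO2/MeCN with 0.1% AcOH, 10 °C; (R)-fraction: AcOH, 60 °C, recycled; crystallization from cold MeCN/toluene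
Reagents that add atoms: none
Why: No bond is made: chromatographic resolution on a chiral stationary phase should deliver the (S)-enantiomer (configuration to be assigned by anomalous-dispersion X-ray diffraction), the (R)-fraction is racemized through the ring-opened formyl acid and recycled (dynamic resolution), and crystallization from cold, base-free solvent holds the configuration in the lattice.

**Compound list**

1 | 3,4-dimethoxyphenol | COc1ccc(O)cc1OC | starting material
2 | N,N-diethylcarbamoyl chloride | CCN(CC)C(Cl)=O | starting material
3 | 3,4-dimethoxyphenyl N,N-diethylcarbamate | CCN(CC)C(=O)Oc1ccc(OC)c(OC)c1 | intermediate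
4 | N,N-dimethylmethylideneammonium iodide (Eschenmoser's salt) | C=[N+](C)C.[I-] | starting material
5 | 2-lithio-3,4-dimethoxyphenyl N,N-diethylcarbamate | CCN(CC)C(=O)Oc1ccc(OC)c(OC)c1[Li] | intermediate
6 | {6-[(diethylcarbamoyl)oxy]-2,3-dimethoxyphenyl}magnesium bromide | CCN(CC)C(=O)Oc1ccc(OC)c(OC)c1[Mg]Br | intermediate
7 | 2-[(dimethylamino)methyl]-3,4-dimethoxyphenyl N,N-diethylcarbamate | CCN(CC)C(=O)Oc1ccc(OC)c(OC)c1CN(C)C | intermediate
8 | N,N-dimethylformamide | CN(C)C=O | starting material
9 | 2-[(dimethylamino)methyl]-6-lithio-3,4-dimethoxyphenyl N,N-diethylcarbamate | CCN(CC)C(=O)Oc1c([Li])cc(OC)c(OC)c1CN(C)C | intermediate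
10 | lithium 2-(diethylcarbamoyl)-6-[(dimethylamino)methyl]-4,5-dimethoxyphenolate | CCN(CC)C(=O)c1cc(OC)c(OC)c(CN(C)C)c1[O-].[Li+] | intermediate
11 | lithium 2-(diethylcarbamoyl)-6-[(dimethylamino)methyl]-3-lithio-4,5-dimethoxyphenolate | CCN(CC)C(=O)c1c([Li])c(OC)c(OC)c(CN(C)C)c1[O-].[Li+] | intermediate
12 | N,N-diethyl 3-[(dimethylamino)methyl]-6-formyl-2-hydroxy-4,5-dimethoxybenzamide | CCN(CC)C(=O)c1c(C=O)c(OC)c(OC)c(CN(C)C)c1O | intermediate
13 | N,N-diethyl 3-[(dimethylamino)methyl]-6-formyl-2,5-dihydroxy-4-methoxybenzamide | CCN(CC)C(=O)c1c(C=O)c(O)c(OC)c(CN(C)C)c1O | intermediate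
14 | 3-fluoro-5-methylphenol | Cc1cc(O)cc(F)c1 | starting material
15 | 1-fluoro-3-methoxy-5-methylbenzene | COc1cc(C)cc(F)c1 | intermediate
16 | (2-fluoro-6-methoxy-4-methylphenyl)lithium | COc1cc(C)cc(F)c1[Li] | intermediate
17 | 2-fluoro-6-methoxy-4-methylbenzaldehyde | COc1cc(C)cc(F)c1C=O | intermediate
18 | 3-bromo-2-fluoro-6-methoxy-4-methylbenzaldehyde | COc1cc(C)c(Br)c(F)c1C=O | intermediate
19 | lithium (3-bromo-2-fluoro-6-methoxy-4-methylphenyl){[2-(dimethylamino)ethyl](methyl)amino}methanolate | COc1cc(C)c(Br)c(F)c1C([O-])N(C)CCN(C)C.[Li+] | intermediate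
20 | lithium {[2-(dimethylamino)ethyl](methyl)amino}(2-fluoro-3-lithio-6-methoxy-4-methylphenyl)methanolate | COc1cc(C)c([Li])c(F)c1C([O-])N(C)CCN(C)C.[Li+] | intermediate
21 | tert-butyl 2-fluoro-3-formyl-4-methoxy-6-methylbenzoate | COc1cc(C)c(C(=O)OC(C)(C)C)c(F)c1C=O | intermediate
22 | tert-butyl 2-{3-(diethylcarbamoyl)-5-[(dimethylamino)methyl]-2-formyl-4-hydroxy-6-methoxyphenoxy}-3-formyl-4-methoxy-6-methylbenzoate | CCN(CC)C(=O)c1c(C=O)c(Oc2c(C=O)c(OC)cc(C)c2C(=O)OC(C)(C)C)c(OC)c(CN(C)C)c1O | intermediate
23 | 2-{3-(diethylcarbamoyl)-5-[(dimethylamino)methyl]-2-formyl-4,6-dihydroxyphenoxy}-3-formyl-4-hydroxy-6-methylbenzoic acid | CCN(CC)C(=O)c1c(C=O)c(Oc2c(C=O)c(O)cc(C)c2C(=O)O)c(O)c(CN(C)C)c1O | intermediate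
24 | N,N-diethyl 9-[(dimethylamino)methyl]-4,6-diformyl-3,8-dihydroxy-1-methyl-11-oxo-11H-dibenzo[b,e][1,4]dioxepine-7-carboxamide | CCN(CC)C(=O)c1c(C=O)c2Oc3c(C=O)c(O)cc(C)c3C(=O)Oc2c(CN(C)C)c1O | intermediate
25 | 1-[7-(diethylcarbamoyl)-4,6-diformyl-3,8-dihydroxy-1-methyl-11-oxo-11H-dibenzo[b,e][1,4]dioxepin-9-yl]-N,N,N-trimethylmethanaminium iodide | CCN(CC)C(=O)c1c(C=O)c2Oc3c(C=O)c(O)cc(C)c3C(=O)Oc2c(C[N+](C)(C)C)c1O.[I-] | intermediate
26 | [7-(diethylcarbamoyl)-4,6-diformyl-3,8-dihydroxy-1-methyl-11-oxo-11H-dibenzo[b,e][1,4]dioxepin-9-yl]methyl acetate | CCN(CC)C(=O)c1c(C=O)c2Oc3c(C=O)c(O)cc(C)c3C(=O)Oc2c(COC(C)=O)c1O | intermediate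
27 | rac-galbinic acid (racemic at the lactol carbon) | CC(=O)OCc1c(O)c2c(c3c1OC(=O)c1c(C)cc(O)c(C=O)c1O3)C(O)OC2=O | intermediate
28 | (S)-galbinic acid | CC(=O)OCc1c(O)c2c(c3c1OC(=O)c1c(C)cc(O)c(C=O)c1O3)[C@@H](O)OC2=O | target

**Count and risks**

Total steps: 14. Longest linear sequence: 10 steps (steps 1–4 and 9–14); ring A is made in steps 5–8.

Step 3. The second deprotonation has to be done on a lithium phenolate; the build-up of charge may leave the last ring hydrogen untouched or let s-BuLi add to the amide. Fallback, from 7 back to 12: run only the carbamoyl shift (s-BuLi, TMEDA, −78 °C to rt, NH4Cl) and isolate the neutral salicylamide N,N-diethyl 3-[(dimethylamino)methyl]-2-hydroxy-4,5-dimethoxybenzamide F1. Cap its phenol with TBSOTf and 2,6-lutidine to give the silyl ether N,N-diethyl 2-[(tert-butyldimethylsilyl)oxy]-3-[(dimethylamino)methyl]-4,5-dimethoxybenzamide F2. Lithiate this neutral amide between the amide and the methoxyl (s-BuLi, TMEDA, −78 °C) and quench with DMF to give N,N-diethyl 2-[(tert-butyldimethylsilyl)oxy]-3-[(dimethylamino)methyl]-6-formyl-4,5-dimethoxybenzamide F3. Bu4NF then returns 12.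

Step 9. The phenolate beside the formyl group is chelated and flanked on both sides, and the fluoride is doubly ortho-substituted; substitution may stall or go through the other phenol. Fallback, from 13 back to 22: HCl in MeOH at 65 °C turns the ortho-formyl amide into the methyl pseudo-ester 6-[(dimethylamino)methyl]-4,7-dihydroxy-3,5-dimethoxy-2-benzofuran-1(3H)-one F4. In F4 the phenol next to the lactone carbonyl is tied up by a hydrogen bond, and the phenol to be arylated is no longer conjugated with a carbonyl. Substitution on 21 (Cs2CO3, DMSO) should then give tert-butyl 2-({6-[(dimethylamino)methyl]-7-hydroxy-3,5-dimethoxy-1-oxo-1,3-dihydro-2-benzofuran-4-yl}oxy)-3-formyl-4-methoxy-6-methylbenzoate F5. Me2AlNEt2 (from AlMe3 and Et2NH, toluene, 40 °C) reopens the pseudo-ester to the diethylamide and the aldehyde, which is 22.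

Step 14. The enantiomers may interconvert on the time scale of the separation, so that no clean cut is possible. Fallback, from 27 back to 28 (no new compound, F0): crystallization-induced deracemization. A slurry of 27 in acetic acid with a trace of NaOAc, which keeps the dissolved lactol racemizing, is ground with glass beads and seeded with (S)-crystals from an analytical-scale separation (attrition-enhanced deracemization). This applies if the racemate crystallizes as a conglomerate, which has to be established first.

**Further compounds**

F1 | step 3 | N,N-diethyl 3-[(dimethylamino)methyl]-2-hydroxy-4,5-dimethoxybenzamide | CCN(CC)C(=O)c1cc(OC)c(OC)c(CN(C)C)c1O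
F2 | step 3 | N,N-diethyl 2-[(tert-butyldimethylsilyl)oxy]-3-[(dimethylamino)methyl]-4,5-dimethoxybenzamide | CCN(CC)C(=O)c1cc(OC)c(OC)c(CN(C)C)c1O[Si](C)(C)C(C)(C)C
F3 | step 3 | N,N-diethyl 2-[(tert-butyldimethylsilyl)oxy]-3-[(dimethylamino)methyl]-6-formyl-4,5-dimethoxybenzamide | CCN(CC)C(=O)c1c(C=O)c(OC)c(OC)c(CN(C)C)c1O[Si](C)(C)C(C)(C)C
F4 | step 9 | 6-[(dimethylamino)methyl]-4,7-dihydroxy-3,5-dimethoxy-2-benzofuran-1(3H)-one (racemic) | COC1OC(=O)c2c(O)c(CN(C)C)c(OC)c(O)c12
F5 | step 9 | tert-butyl 2-({6-[(dimethylamino)methyl]-7-hydroxy-3,5-dimethoxy-1-oxo-1,3-dihydro-2-benzofuran-4-yl}oxy)-3-formyl-4-methoxy-6-methylbenzoate (racemic) | COC1OC(=O)c2c(O)c(CN(C)C)c(OC)c(Oc3c(C=O)c(OC)cc(C)c3C(=O)OC(C)(C)C)c12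
F0 | step 14 | none | none
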